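**Strategy.** The route rests on disconnecting the C4a–C5 bond of ring B (C-4a, C-5, C-6, C-7, C-8, C-8a). The key step copies the bisabolyl-to-cadinyl closure of sesquiterpene biosynthesis: the trisubstituted alkene of a citronellal-derived side chain attacks C-4a of a Lewis-acid-activated cyclohexenone (ring A) in an intramolecular ene-type cyclisation. This closes ring B, sets C-4a and C-5, and leaves an isopropenyl group (hydrated later) and a C-1 ketone (later the C1=C8a alkene). It exploits the carbinol-bearing C-5 next to the allylic ring-fusion C-4a, and the C-8 methyl beside sp2 C-8a for stereocontrol. The precursor is a monocyclic 2,6,6-trisubstituted cyclohexenone.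

Key step: step 7

Remark (assumptions): (R)-citronellal, citropten and the two Grignard reagents are taken as commercial. Locants C-1 to C-8a are those of the octahydronaphthalene core (C-1 carbonyl or olefinic CH, C-2 quaternary, C-4a ring-fusion CH, C-5 CH bearing the three-carbon unit, C-8 CHCH3, C-8a sp2 fusion carbon). Centres that are erased later are drawn without configuration. Changes of R/S at unchanged centres between 12 and 17 are priority effects only.

Step 1
Reactants: 1 (R)-citronellal; 2 vinylmagnesium bromide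
Product: 3 (5R)-5,9-dimethyldeca-1,8-dien-3-ol (both C-3 epimers)
Conditions: CH2=CHMgBr, THF, −78 → 0 °C; aq. NH4Cl
Reagents that add atoms: vinylmagnesium bromide (2), C=C[Mg]Br
Why: Grignard 1,2-addition to the aldehyde; the new carbinol centre is not controlled because it is oxidised in step 2.

Step 2
Reactants: 3 (5R)-5,9-dimethyldeca-1,8-dien-3-ol
Product: 4 (5R)-5,9-dimethyldeca-1,8-dien-3-one
Conditions: Dess–Martin periodinane, NaHCO3, CH2Cl2, 0 → 23 °C
Reagents that add atoms: none
Why: Dess–Martin oxidation of the allylic alcohol should give the vinyl ketone under mild conditions, and the C-5 stereocentre is β to the carbonyl and cannot epimerise.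

Step 3
Reactants: 5 citropten (5,7-dimethoxycoumarin); 6 isobutylmagnesium bromide
Product: 7 (4S)-5,7-dimethoxy-4-(2-methylpropyl)-3,4-dihydro-2H-chromen-2-one
Conditions: i-BuMgBr, CuBr·SMe2 (5 mol %), 1-[2-(diphenylphosphino)ferrocenyl]ethyldicyclohexylphosphine (6 mol %, the enantiomer that delivers 4S), CH2Cl2, −78 °C; aq. NH4Cl
Reagents that add atoms: isobutylmagnesium bromide (6), CC(C)C[Mg]Br
Why: Copper-catalysed asymmetric conjugate addition of a Grignard reagent to the coumarin, in which the chiral ferrocenyl diphosphine–copper complex selects the face of C-4 and sets the benzylic stereocentre.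

Step 4
Reactants: 7 (4S)-4-isobutyl-5,7-dimethoxychroman-2-one; 4 (5R)-5,9-dimethyldeca-1,8-dien-3-one
Product: 10 (9S)-6,8-dimethoxy-4-[(2R)-6-methylhept-5-en-2-yl]-9-(2-methylpropyl)-1,2,9,9a-tetrahydro-3H-xanthen-3-one, via Michael adduct 8 (not isolated), via phenolic cyclohexanedione 9 (not isolated)
Conditions: LiN(SiMe3)2 (1.1 equiv), THF, −78 °C; 4, −78 → 23 °C; aq. HCl; then TsOH·H2O (5 mol %), 4 Å MS, CH2Cl2, 23 °C
Reagents that add atoms: none
Why: Michael addition of the lactone enolate to the vinyl ketone, Claisen acylation of the equilibrated ketone enolate by the aryl ester (a Michael–Claisen annulation that builds ring A) and acid-catalysed cyclodehydration of the freed phenol onto the neighbouring carbonyl should give the vinylogous aryl ester; C-9a is uncontrolled and is erased in step 6.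

Step 5
Reactants: 10 tetrahydroxanthenone
Product: 12 6-[(1S)-1-(2-hydroxy-4,6-dimethoxyphenyl)-3-methylbutyl]-2-[(2R)-6-methylhept-5-en-2-yl]cyclohex-2-en-1-one (C-6 epimers), via allylic alcohol 11 (not isolated)
Conditions: i-Bu2AlH, CH2Cl2, −78 °C; then 0.5 M HCl, THF, 0 °C
Reagents that add atoms: water, O
Why: Stork–Danheiser transposition, in which 1,2-reduction of the vinylogous ester carbonyl followed by acid hydrolysis of the aryl enol ether with loss of the allylic hydroxyl places the carbonyl next to C-6 and frees the phenol.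

Step 6
Reactants: 12 phenolic cyclohexenone
Product: 14 (6R)-6-methyl-2-[(2R)-6-methylhept-5-en-2-yl]-6-[(1R)-3-methyl-1-(2,4,6-trimethoxyphenyl)butyl]cyclohex-2-en-1-one, via C-methylated phenol 13 (not isolated)
Conditions: LiN(i-Pr)2 (2.1 equiv), THF, −78 °C; MeI (excess), DMPU, −78 → 23 °C
Reagents that add atoms: iodomethane, CI
Why: Kinetic α′-deprotonation gives the cross-conjugated dienolate, and enolate alkylation should set the quaternary centre on the face predicted both by the allylic-strain rotamer (benzylic H eclipsing the enolate C–O, attack anti to the aryl group) and by the lithium-bridged phenoxide rotamer (attack anti to isobutyl); the phenoxide is O-methylated on warming (Williamson ether synthesis).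

Step 7
Reactants: 14 trimethoxyaryl cyclohexenone
Product: 15 (2R,4aR,5S,8R)-2,8-dimethyl-2-[(1R)-3-methyl-1-(2,4,6-trimethoxyphenyl)butyl]-5-(prop-1-en-2-yl)octahydronaphthalen-1(2H)-one (C-8a epimers)
Conditions: Me2AlCl (2.5 equiv), CH2Cl2, −78 → 0 °C; aq. HCl
Reagents that add atoms: none
Why: Me2AlCl binds the ring A carbonyl, the enone β-carbon (C-4a of 15) is attacked by the less substituted carbon of the side-chain alkene (C-5), and the tertiary 2-propyl cation/aluminium enolate zwitterion collapses by 1,5-proton transfer from a methyl group to give the isopropenyl ketone. This is the Lewis-acid-induced conjugate addition of an alkene to an enone, a stepwise type 1 intramolecular ene reaction, and it mirrors the allyl-cation/prenyl closure that turns a bisabolyl into a cadinyl skeleton. Ring B closes as a six-membered ring, endo with respect to the enone C=C (both carbons become ring members) and exo with respect to the donor alkene, through a chair. C-4a is controlled by the side-chain methyl centre (C-8): in the chair its hydrogen, not its methyl, lies in the enone plane beside the aluminium-bound carbonyl oxygen (allylic strain), so the methyl is axial and the chain reaches the ring A face that puts H-4a cis to that methyl. C-5 is controlled by the equatorial placement of the developing 2-propyl cation in the same chair, which gives trans H-4a/H-5; C-8a is uncontrolled and is removed in step 8. The step needs 1,4- rather than 1,2-attack and proton loss rather than hydride shifts (secured by the quaternary C-2 flanking the carbonyl and by the mild, proton-scavenging Me2AlCl), and it needs the face selectivity above, which the allylic strain must enforce against any bias from the quaternary centre.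

Step 8
Reactants: 15 bicyclic ketone
Product: 16 (2R,4aR,5S,8R)-2,8-dimethyl-2-[(1S)-3-methyl-1-(2,4,6-trimethoxyphenyl)butyl]-5-(prop-1-en-2-yl)-2,3,4,4a,5,6,7,8-octahydronaphthalen-1-yl trifluoromethanesulfonate
Conditions: KN(SiMe3)2, THF, −78 → 0 °C; N-(5-chloropyridin-2-yl)-N-(trifluoromethylsulfonyl)trifluoromethanesulfonamide, −78 → 0 °C; aq. NH4Cl
Reagents that add atoms: N-(5-chloropyridin-2-yl)-N-(trifluoromethylsulfonyl)trifluoromethanesulfonamide, O=S(=O)(N(c1ccc(Cl)cn1)S(=O)(=O)C(F)(F)F)C(F)(F)F
Why: The ketone can enolise only towards C-8a because C-2 is quaternary, so O-triflation of the potassium enolate should place the enol triflate double bond regiospecifically at C1=C8a.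

Step 9
Reactants: 16 enol triflate
Product: 17 2-[(1S)-1-[(2S,4aR,5S,8R)-2,8-dimethyl-5-(prop-1-en-2-yl)-2,3,4,4a,5,6,7,8-octahydronaphthalen-2-yl]-3-methylbutyl]-1,3,5-trimethoxybenzene
Conditions: Pd(OAc)2 (5 mol %), PPh3 (10 mol %), HCO2H, n-Bu3N, DMF, 60 °C
Reagents that add atoms: none
Why: Palladium-catalysed formate reduction of the enol triflate (oxidative addition, formate exchange, decarboxylation, reductive elimination) should replace OTf by H without moving the double bond or touching the isopropenyl group.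

Step 10
Reactants: 17 diene
Product: 19 2-[(1S,4R,6S,8aR)-4,6-dimethyl-6-[(1S)-3-methyl-1-(2,4,6-trimethoxyphenyl)butyl]-1,2,3,4,6,7,8,8a-octahydronaphthalen-1-yl]propan-2-ol, via tertiary hydroperoxide 18 (not isolated)
Conditions: Co(acac)2 (20 mol %), PhSiH3, O2 (1 atm), THF, 23 °C; then PPh3
Reagents that add atoms: dioxygen, O=O
Why: Mukaiyama hydration, in which hydrogen-atom transfer to the 1,1-disubstituted alkene gives the tertiary radical (Markovnikov) that traps O2, while the hindered trisubstituted C1=C8a alkene should react far more slowly; no stereocentre is created.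

Step 11
Reactants: 19 tertiary alcohol
Product: 21 5-[(1S)-1-[(2S,4aR,5S,8R)-5-(2-hydroxypropan-2-yl)-2,8-dimethyl-2,3,4,4a,5,6,7,8-octahydronaphthalen-2-yl]-3-methylbutyl]-2,4,6-trimethoxybenzene-1,3-dicarbaldehyde, via monoformyl amino-alkoxide adduct 20 (not isolated)
Conditions: n-BuLi (2.2 equiv), TMEDA, THF, 0 °C; DMF (1.1 equiv), −78 → 0 °C; n-BuLi (1.5 equiv), 0 °C; DMF (excess); aq. NH4Cl
Reagents that add atoms: N,N-dimethylformamide, CN(C)C=O
Why: Directed ortho-metalation, in which each aryl C–H lies between two methoxy groups and is lithiated after deprotonation of the alcohol, the first formyl group staying masked as its lithium α-amino alkoxide while the second position is lithiated and formylated.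

Step 12
Reactants: 21 trimethoxy dialdehyde
Product: 22 5-[(1S)-1-[(2S,4aR,5S,8R)-5-(2-hydroxypropan-2-yl)-2,8-dimethyl-2,3,4,4a,5,6,7,8-octahydronaphthalen-2-yl]-3-methylbutyl]-2,4,6-trihydroxybenzene-1,3-dicarbaldehyde (target)
Conditions: NaSEt (excess), DMF, 120 °C; cold dilute aq. HCl
Reagents that add atoms: none
Why: Nucleophilic (SN2) O-demethylation by thiolate, each methoxy group being activated by an ortho formyl group that stabilises the departing phenoxide, under basic conditions that should spare the tertiary alcohol and the alkene.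

**Compound list**

1 | (R)-citronellal, (3R)-3,7-dimethyloct-6-enal | O=CC[C@H](C)CCC=C(C)C | starting material
2 | vinylmagnesium bromide | C=C[Mg]Br | starting material
3 | (5R)-5,9-dimethyldeca-1,8-dien-3-ol (C-3 epimers) | C=CC(O)C[C@H](C)CCC=C(C)C | intermediate
4 | (5R)-5,9-dimethyldeca-1,8-dien-3-one | C=CC(=O)C[C@H](C)CCC=C(C)C | intermediate
5 | citropten, 5,7-dimethoxy-2H-chromen-2-one | COc1cc(OC)c2ccc(=O)oc2c1 | starting material
6 | isobutylmagnesium bromide | CC(C)C[Mg]Br | starting material
7 | (4S)-5,7-dimethoxy-4-(2-methylpropyl)-3,4-dihydro-2H-chromen-2-one | CC(C)C[C@H]1CC(=O)Oc2cc(OC)cc(OC)c21 | intermediate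
8 | Michael adduct, (4S)-3-[(5R)-5,9-dimethyl-3-oxodec-8-en-1-yl]-5,7-dimethoxy-4-(2-methylpropyl)chroman-2-one (C-3 epimers) | CC(C)C[C@H]1C(CCC(=O)C[C@H](C)CCC=C(C)C)C(=O)Oc2cc(OC)cc(OC)c21 | intermediate
9 | phenolic cyclohexanedione, 4-[(1S)-1-(2-hydroxy-4,6-dimethoxyphenyl)-3-methylbutyl]-2-[(2R)-6-methylhept-5-en-2-yl]cyclohexane-1,3-dione (ring centres undefined) | CC(C)C[C@H](c1c(O)cc(OC)cc1OC)C1CCC(=O)C([C@H](C)CCC=C(C)C)C1=O | intermediate
10 | (9S)-6,8-dimethoxy-4-[(2R)-6-methylhept-5-en-2-yl]-9-(2-methylpropyl)-1,2,9,9a-tetrahydro-3H-xanthen-3-one (C-9a epimers) | CC(C)C[C@H]1C2CCC(=O)C([C@H](C)CCC=C(C)C)=C2Oc2cc(OC)cc(OC)c21 | intermediate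
11 | allylic alcohol, (9S)-6,8-dimethoxy-4-[(2R)-6-methylhept-5-en-2-yl]-9-(2-methylpropyl)-2,3,9,9a-tetrahydro-1H-xanthen-3-ol (epimers) | CC(C)C[C@H]1C2CCC(O)C([C@H](C)CCC=C(C)C)=C2Oc2cc(OC)cc(OC)c21 | intermediate
12 | 6-[(1S)-1-(2-hydroxy-4,6-dimethoxyphenyl)-3-methylbutyl]-2-[(2R)-6-methylhept-5-en-2-yl]cyclohex-2-en-1-one (C-6 epimers) | CC(C)C[C@H](c1c(O)cc(OC)cc1OC)C1CCC=C([C@H](C)CCC=C(C)C)C1=O | intermediate
13 | C-methylated phenol, (6R)-6-[(1R)-1-(2-hydroxy-4,6-dimethoxyphenyl)-3-methylbutyl]-6-methyl-2-[(2R)-6-methylhept-5-en-2-yl]cyclohex-2-en-1-one | CC(C)C[C@H](c1c(O)cc(OC)cc1OC)[C@@]1(C)CCC=C([C@H](C)CCC=C(C)C)C1=O | intermediate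
14 | (6R)-6-methyl-2-[(2R)-6-methylhept-5-en-2-yl]-6-[(1R)-3-methyl-1-(2,4,6-trimethoxyphenyl)butyl]cyclohex-2-en-1-one | CC(C)C[C@H](c1c(OC)cc(OC)cc1OC)[C@@]1(C)CCC=C([C@H](C)CCC=C(C)C)C1=O | intermediate
15 | (2R,4aR,5S,8R)-2,8-dimethyl-2-[(1R)-3-methyl-1-(2,4,6-trimethoxyphenyl)butyl]-5-(prop-1-en-2-yl)octahydronaphthalen-1(2H)-one (C-8a epimers) | CC(C)C[C@H](c1c(OC)cc(OC)cc1OC)[C@]1(C)C(=O)C2[C@H](C)CC[C@H](C(C)=C)[C@H]2CC1 | intermediate
16 | (2R,4aR,5S,8R)-2,8-dimethyl-2-[(1S)-3-methyl-1-(2,4,6-trimethoxyphenyl)butyl]-5-(prop-1-en-2-yl)-2,3,4,4a,5,6,7,8-octahydronaphthalen-1-yl trifluoromethanesulfonate | CC(C)C[C@H](c1c(OC)cc(OC)cc1OC)[C@]1(C)C(OS(=O)(=O)C(F)(F)F)=C2[C@H](C)CC[C@H](C(C)=C)[C@H]2CC1 | intermediate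
17 | 2-[(1S)-1-[(2S,4aR,5S,8R)-2,8-dimethyl-5-(prop-1-en-2-yl)-2,3,4,4a,5,6,7,8-octahydronaphthalen-2-yl]-3-methylbutyl]-1,3,5-trimethoxybenzene | CC(C)C[C@H](c1c(OC)cc(OC)cc1OC)[C@]1(C)C=C2[C@H](C)CC[C@H](C(C)=C)[C@H]2CC1 | intermediate
18 | tertiary hydroperoxide, the 2-hydroperoxypropan-2-yl analogue of 19 | CC(C)C[C@H](c1c(OC)cc(OC)cc1OC)[C@]1(C)C=C2[C@H](C)CC[C@H](C(C)(C)OO)[C@H]2CC1 | intermediate
19 | 2-[(1S,4R,6S,8aR)-4,6-dimethyl-6-[(1S)-3-methyl-1-(2,4,6-trimethoxyphenyl)butyl]-1,2,3,4,6,7,8,8a-octahydronaphthalen-1-yl]propan-2-ol | CC(C)C[C@H](c1c(OC)cc(OC)cc1OC)[C@]1(C)C=C2[C@H](C)CC[C@H](C(C)(C)O)[C@H]2CC1 | intermediate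
20 | monoformyl amino-alkoxide adduct of 19 (drawn as the neutral hemiaminal; present as its dilithium alkoxide) | CC(C)C[C@H](c1c(OC)cc(OC)c(C(O)N(C)C)c1OC)[C@]1(C)C=C2[C@H](C)CC[C@H](C(C)(C)O)[C@H]2CC1 | intermediate
21 | 5-[(1S)-1-[(2S,4aR,5S,8R)-5-(2-hydroxypropan-2-yl)-2,8-dimethyl-2,3,4,4a,5,6,7,8-octahydronaphthalen-2-yl]-3-methylbutyl]-2,4,6-trimethoxybenzene-1,3-dicarbaldehyde | CC(C)C[C@H](c1c(OC)c(C=O)c(OC)c(C=O)c1OC)[C@]1(C)C=C2[C@H](C)CC[C@H](C(C)(C)O)[C@H]2CC1 | intermediate
22 | 5-[(1S)-1-[(2S,4aR,5S,8R)-5-(2-hydroxypropan-2-yl)-2,8-dimethyl-2,3,4,4a,5,6,7,8-octahydronaphthalen-2-yl]-3-methylbutyl]-2,4,6-trihydroxybenzene-1,3-dicarbaldehyde | CC(C)C[C@H](c1c(O)c(C=O)c(O)c(C=O)c1O)[C@]1(C)C=C2[C@H](C)CC[C@H](C(C)(C)O)[C@H]2CC1 | target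

Total steps: 12. Longest linear sequence: 11 (steps 1, 2 and 4 to 12).

**Steps most likely to fail**

Step 7 (key step). The side-chain alkene may attack the wrong face of ring A, because the C-2 quaternary centre and the side-chain methyl can oppose each other. The zwitterion may also be diverted into hydride shift or cyclobutane closure before proton transfer, or the unactivated alkene may fail to engage the hindered enone. The fallback sets out from 14 and replaces the alkene by a stronger, cleanly terminating nucleophile. Allylic oxidation of the terminal (E)-methyl group (SeO2 cat., t-BuOOH, CH2Cl2) should give the (E)-allylic alcohol F1. Acetylation (Ac2O, pyridine) gives the allylic acetate F2. Palladium-catalysed silylation (Me3SiSiMe3, Pd(dba)2, LiCl, DMF, 100 °C) gives the allylsilane F3. An intramolecular Hosomi–Sakurai conjugate addition (EtAlCl2 or TiCl4, CH2Cl2, −78 °C) then closes ring B through the same chair, with loss of the silyl group generating the isopropenyl group directly. The fallback comes back to the route at 15.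

Step 6. Methylation of the dienolate may show poor facial selectivity, since only an exocyclic stereocentre directs it, and γ-deprotonation may compete. The fallback sets out from 7 and 4 and builds the quaternary centre on the rigid lactone, where the second substituent enters trans to the C-4 isobutyl group. Lactone 7 is converted (t-BuMe2SiOTf, Et3N) into the silyl ketene acetal F4. Mukaiyama–Michael addition to 4 (catalytic t-BuMe2SiOTf, CH2Cl2, −78 °C) gives the silyl enol ether F5, in which the ketone stays masked. Methylation (LiN(i-Pr)2, MeI, THF, −78 °C) gives the C-3 quaternary lactone F6 with methyl trans to isobutyl. Bu4NF releases the ketone enolate, which undergoes the Claisen cyclisation to the phenolic 4-methyl dione F7 (not isolated). TsOH then closes the 9a-methyl tetrahydroxanthenone F8. Reduction with i-Bu2AlH gives the allylic alcohol F9 (not isolated), and dilute HCl gives 13, which is isolated here. O-Methylation (K2CO3, MeI, acetone) returns the route at 14.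

Step 11. The second lithiation may stay incomplete, or n-BuLi may add to the masked first aldehyde, so that mono-formylated material results. The fallback sets out from 19 and separates the two formylations. A single lithiation–formylation (n-BuLi, TMEDA, THF, 0 °C; DMF) gives the monoaldehyde F10. Condensation with N,N′-dimethylethane-1,2-diamine (toluene, 4 Å MS) gives the base-stable imidazolidine F11. Lithiation of the remaining position between two methoxy groups (s-BuLi, TMEDA, THF, −78 °C) and quenching with DMF gives the formyl imidazolidine F12. Brief treatment with dilute aqueous acid cleaves the aminal, and the fallback comes back to the route at 21.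

**Further compounds**

F1 | step 7 | (E)-allylic alcohol, 14 with the terminal (E)-methyl group of the side chain oxidised to CH2OH | CC(C)C[C@H](c1c(OC)cc(OC)cc1OC)[C@@]1(C)CCC=C([C@H](C)CC/C=C(\C)CO)C1=O
F2 | step 7 | allylic acetate of F1 | CC(C)C[C@H](c1c(OC)cc(OC)cc1OC)[C@@]1(C)CCC=C([C@H](C)CC/C=C(\C)COC(C)=O)C1=O
F3 | step 7 | allylsilane, F1 with CH2OH replaced by CH2SiMe3 | CC(C)C[C@H](c1c(OC)cc(OC)cc1OC)[C@@]1(C)CCC=C([C@H](C)CC/C=C(\C)C[Si](C)(C)C)C1=O
F4 | step 6 | silyl ketene acetal, (4S)-2-(tert-butyldimethylsilyloxy)-5,7-dimethoxy-4-(2-methylpropyl)-4H-chromene | CC(C)C[C@H]1C=C(O[Si](C)(C)C(C)(C)C)Oc2cc(OC)cc(OC)c21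
F5 | step 6 | silyl enol ether, Mukaiyama–Michael adduct of F4 and 4 (C-3 epimers, enol ether geometry undefined) | CC(C)C[C@H]1C(CC=C(O[Si](C)(C)C(C)(C)C)C[C@H](C)CCC=C(C)C)C(=O)Oc2cc(OC)cc(OC)c21
F6 | step 6 | C-3 quaternary lactone, F5 methylated at C-3 trans to the C-4 isobutyl group | CC(C)C[C@H]1[C@@](C)(CC=C(O[Si](C)(C)C(C)(C)C)C[C@H](C)CCC=C(C)C)C(=O)Oc2cc(OC)cc(OC)c21
F7 | step 6 | phenolic 4-methyl dione, the 4-methyl analogue of 9 | CC(C)C[C@H](c1c(O)cc(OC)cc1OC)[C@@]1(C)CCC(=O)C([C@H](C)CCC=C(C)C)C1=O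
F8 | step 6 | 9a-methyl tetrahydroxanthenone, the 9a-methyl analogue of 10 | CC(C)C[C@H]1[C@@]2(C)CCC(=O)C([C@H](C)CCC=C(C)C)=C2Oc2cc(OC)cc(OC)c21
F9 | step 6 | allylic alcohol, the 9a-methyl analogue of 11 | CC(C)C[C@H]1[C@@]2(C)CCC(O)C([C@H](C)CCC=C(C)C)=C2Oc2cc(OC)cc(OC)c21
F10 | step 11 | monoaldehyde, 19 bearing one formyl group between two methoxy groups | CC(C)C[C@H](c1c(OC)cc(OC)c(C=O)c1OC)[C@]1(C)C=C2[C@H](C)CC[C@H](C(C)(C)O)[C@H]2CC1
F11 | step 11 | imidazolidine, the 1,3-dimethylimidazolidin-2-yl aminal of F10 | CC(C)C[C@H](c1c(OC)cc(OC)c(C3N(C)CCN3C)c1OC)[C@]1(C)C=C2[C@H](C)CC[C@H](C(C)(C)O)[C@H]2CC1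
F12 | step 11 | formyl imidazolidine, F11 formylated at the remaining aryl position | CC(C)C[C@H](c1c(OC)c(C=O)c(OC)c(C3N(C)CCN3C)c1OC)[C@]1(C)C=C2[C@H](C)CC[C@H](C(C)(C)O)[C@H]2CC1
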